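**Plan**
- Numbering: chromone locants, primed for the 8-hydroxy unit (unit B) and unprimed for the 6-hydroxy unit (unit A); ring A is the benzene ring of unit A.
- Cuts, backwards: the 8'-O–CH3 ether; O1–C2 and C2–C3 of the unit A pyranone; C8a–C4a and C5–C6 of ring A; the aryl–alkyne bond at C5' (the later C5–C5' biaryl bond); O1'–C2' and C2'–C3' of the unit B pyranone.
- Enabling feature: ring A is a hydroquinone with oxygen on C8a and C6 (para). The two carbons joining them on one side, C4a (acyl-bearing) and C5 (bearing C5'), are adjacent, so they can be the two sp carbons of an aryl ynone, while C6, C7, C8, C8a and both oxygens come from a 2,5-dioxygenated furan.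
- Forward: unit B pyranone on a brominated arene; alkynylation and oxidation to the ynone; ring A by [4+2] cycloaddition and bridge collapse at the quinone level; reduction; unit A pyranone; O-demethylation.
- Stereochemistry: the target has no stereocentre; the centres that appear on the way (compounds 3, 10, 14) are erased again.

Key step: step 9

Assumption: the target SMILES carries no stereodescriptor, so the hindered C5–C5' axis is treated as unspecified and all biaryl compounds are made as racemates about that axis.

**Step 1**
Reactants: 1 2,3-dimethoxybenzaldehyde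
Product: 2 6-bromo-2,3-dimethoxybenzaldehyde
Conditions: NBS (1.1 equiv), DMF, rt
Reagents that add atoms: N-bromosuccinimide, O=C1CCC(=O)N1Br
Why: Electrophilic aromatic bromination should enter para to the 3-methoxy group (C6), the stronger donor because the flanked 2-methoxy group is twisted out of conjugation.

**Step 2**
Reactants: 2 6-bromo-2,3-dimethoxybenzaldehyde
Product: 3 1-(6-bromo-2,3-dimethoxyphenyl)ethanol (racemic)
Conditions: MeMgBr, THF, 0 °C; then 1 M HCl, 0 °C
Reagents that add atoms: methylmagnesium bromide, C[Mg]Br
Why: Grignard addition to the aldehyde should leave the aryl bromide untouched at 0 °C; the carbinol centre forms as a racemate and is erased in step 3.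

**Step 3**
Reactants: 3 1-(6-bromo-2,3-dimethoxyphenyl)ethanol
Product: 4 1-(6-bromo-2,3-dimethoxyphenyl)ethanone
Conditions: Dess–Martin periodinane, CH2Cl2, rt
Reagents that add atoms: none
Why: Dess–Martin oxidation of a secondary benzylic alcohol is reliable even when both ortho positions are substituted.

**Step 4**
Reactants: 4 1-(6-bromo-2,3-dimethoxyphenyl)ethanone
Product: 5 1-(6-bromo-2-hydroxy-3-methoxyphenyl)ethanone
Conditions: BCl3 (1.2 equiv), CH2Cl2, −78 → 0 °C; then H2O
Reagents that add atoms: none
Why: Chelation-controlled ether cleavage: boron bridges the carbonyl oxygen and the ortho methoxy oxygen, so only the methoxy group next to the acetyl group should be removed.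

**Step 5**
Reactants: 5 1-(6-bromo-2-hydroxy-3-methoxyphenyl)ethanone; 6 ethyl 3-phenylpropanoate
Product: 8 5-bromo-8-methoxy-2-(2-phenylethyl)chromen-4-one, via bromo diketone 7 (not isolated)
Conditions: NaH (4 equiv), 6 (2 equiv), THF, reflux; 1 M HCl quench; then conc. HCl (cat.), AcOH, 100 °C
Reagents that add atoms: none
Why: Crossed Claisen condensation of the phenoxide–enolate dianion with the ester gives the 1,3-diketone, and acid cyclodehydration closes the pyranone, the standard construction of 2-(2-phenylethyl)chromones.

**Step 6**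
Reactants: 8 5-bromo-8-methoxy-2-(2-phenylethyl)chromen-4-one; 9 but-3-yn-2-ol (racemic)
Product: 10 5-(3-hydroxybut-1-yn-1-yl)-8-methoxy-2-(2-phenylethyl)chromen-4-one (racemic)
Conditions: Pd(PPh3)2Cl2 (5 mol %), CuI (10 mol %), Et3N, DMF, 80 °C
Reagents that add atoms: none
Why: Sonogashira coupling: oxidative addition of zerovalent palladium into the C5'–Br bond is helped by the neighbouring carbonyl-bearing ring carbon, and the copper acetylide of 9 then delivers the alkyne.

**Step 7**
Reactants: 10 5-(3-hydroxybut-1-yn-1-yl)-8-methoxy-2-(2-phenylethyl)chromen-4-one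
Product: 11 4-[8-methoxy-4-oxo-2-(2-phenylethyl)chromen-5-yl]but-3-yn-2-one
Conditions: MnO2 (activated, excess), CH2Cl2, rt
Reagents that add atoms: none
Why: MnO2 oxidises propargylic alcohols to conjugated ynones under neutral conditions that should spare the chromone.

**Step 8**
Reactants: 12 succinic anhydride
Product: 13 2,5-bis(trimethylsilyloxy)furan
Conditions: Me3SiCl (2.5 equiv), Et3N (2.5 equiv), ZnCl2 (cat.), MeCN, rt → 40 °C; filtration, distillation under reduced pressure, used at once
Reagents that add atoms: chlorotrimethylsilane, C[Si](C)(C)Cl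
Why: Double enol silylation of the anhydride, driven by formation of the aromatic furan, is the established way to this moisture-sensitive diene.

**Step 9**
Reactants: 11 4-[8-methoxy-4-oxo-2-(2-phenylethyl)chromen-5-yl]but-3-yn-2-one; 13 2,5-bis(trimethylsilyloxy)furan
Product: 15 2-acetyl-3-[8-methoxy-4-oxo-2-(2-phenylethyl)chromen-5-yl]-1,4-benzoquinone, via silyloxy-bridged oxanorbornadiene adduct 14 (not isolated)
Conditions: 13 (1.3 equiv), CH2Cl2, −20 °C → rt; then 0.1 M HCl, THF, 0 °C
Reagents that add atoms: none
Why: The electron-rich bis(silyloxy)furan and the electron-poor ynone should combine in a normal-demand Diels–Alder reaction, concerted but asynchronous, in which furan C2 and C5 bond to the acetyl-bearing and the aryl-bearing alkyne carbon and so create C8a–C4a and C5–C6 of ring A. Ring A closes by this intermolecular [4+2] cycloaddition (the second σ-bond completes the six-membered carbocycle), giving the oxygen-bridged adduct 14 whose two bridgeheads are silyl ketal carbons; the bridge therefore opens with push from a silyloxy oxygen, and loss of hexamethyldisiloxane on mild acid work-up leaves the two quinone carbonyls at C8a and C6. The closest known reaction type is the cycloaddition of 2,5-bis(trimethylsilyloxy)furans with acetylenic dienophiles, which delivers p-benzoquinones after bridge collapse. No stereocentre is set, because the two bridgehead centres of racemic 14 become carbonyl carbons. The step needs chemoselectivity only, since the symmetric diene leaves no regiochemical choice: the conjugated alkyne is far more dienophilic than the donor-substituted C2'=C3' bond of the chromone, and a second addition to the quinone is held back by a small excess of diene and by releasing the quinone only in the acidic quench that also destroys the remaining furan. The crowded C5–C5' bond is not formed here at all, as it is already present as the aryl–alkyne bond of 11.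

**Step 10**
Reactants: 15 2-acetyl-3-[8-methoxy-4-oxo-2-(2-phenylethyl)chromen-5-yl]-1,4-benzoquinone
Product: 16 5-(2-acetyl-3,6-dihydroxyphenyl)-8-methoxy-2-(2-phenylethyl)chromen-4-one
Conditions: Na2S2O4, EtOAc/H2O, rt
Reagents that add atoms: none
Why: Dithionite reduction of an acylquinone to its hydroquinone is fast and should not touch the chromone.

**Step 11**
Reactants: 16 5-(2-acetyl-3,6-dihydroxyphenyl)-8-methoxy-2-(2-phenylethyl)chromen-4-one; 17 3-phenylpropanoyl chloride
Product: 18 2-acetyl-3-[8-methoxy-4-oxo-2-(2-phenylethyl)chromen-5-yl]-1,4-phenylene bis(3-phenylpropanoate)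
Conditions: 17 (2.5 equiv), Et3N, DMAP (cat.), CH2Cl2, 0 °C → rt
Reagents that add atoms: none
Why: DMAP-catalysed O-acylation should esterify both phenols, including the hydrogen-bonded one next to the acetyl group, which is the ester needed for the acyl transfer.

**Step 12**
Reactants: 18 2-acetyl-3-[8-methoxy-4-oxo-2-(2-phenylethyl)chromen-5-yl]-1,4-phenylene bis(3-phenylpropanoate)
Product: 21 6-hydroxy-8'-methoxy-2,2'-bis(2-phenylethyl)-4H,4'H-[5,5'-bichromene]-4,4'-dione, via diketone ester 19 (not isolated), via bichromone ester 20 (not isolated)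
Conditions: LiN(SiMe3)2 (3.5 equiv), THF, −78 → 0 °C; then HCl, MeOH, reflux
Reagents that add atoms: none
Why: Baker–Venkataraman rearrangement: the kinetic lithium enolate of the acetyl group attacks the neighbouring ester carbonyl through a six-membered transition state to give the β-diketone, and in methanolic HCl the freed C8a phenol should close onto the distal ketone with loss of water (cyclodehydration) before slower acid-catalysed methanolysis removes the remaining C6 ester.

**Step 13**
Reactants: 21 6-hydroxy-8'-methoxy-2,2'-bis(2-phenylethyl)-4H,4'H-[5,5'-bichromene]-4,4'-dione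
Product: 22 6,8'-dihydroxy-2,2'-bis(2-phenylethyl)-4H,4'H-[5,5'-bichromene]-4,4'-dione
Conditions: BBr3 (5 equiv), CH2Cl2, −78 °C → rt; then MeOH, H2O
Reagents that add atoms: none
Why: BBr3 cleavage of an aryl methyl ether is routine on methoxychromones and leaves the pyranones and the phenylethyl chains intact.

**Compound list**
1 | 2,3-dimethoxybenzaldehyde | COc1cccc(C=O)c1OC | starting material
2 | 6-bromo-2,3-dimethoxybenzaldehyde | COc1ccc(Br)c(C=O)c1OC | intermediate
3 | 1-(6-bromo-2,3-dimethoxyphenyl)ethanol (racemic) | CC(O)c1c(Br)ccc(OC)c1OC | intermediate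
4 | 1-(6-bromo-2,3-dimethoxyphenyl)ethanone | CC(=O)c1c(Br)ccc(OC)c1OC | intermediate
5 | 1-(6-bromo-2-hydroxy-3-methoxyphenyl)ethanone | CC(=O)c1c(Br)ccc(OC)c1O | intermediate
6 | ethyl 3-phenylpropanoate | CCOC(=O)CCc1ccccc1 | starting material
7 | 1-(6-bromo-2-hydroxy-3-methoxyphenyl)-5-phenylpentane-1,3-dione (not isolated) | O=C(CC(=O)CCc1ccccc1)c1c(Br)ccc(OC)c1O | intermediate
8 | 5-bromo-8-methoxy-2-(2-phenylethyl)chromen-4-one | O=c1cc(CCc2ccccc2)oc2c(OC)ccc(Br)c12 | intermediate
9 | but-3-yn-2-ol (racemic) | CC(O)C#C | starting material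
10 | 5-(3-hydroxybut-1-yn-1-yl)-8-methoxy-2-(2-phenylethyl)chromen-4-one (racemic) | CC(O)C#Cc1ccc(OC)c2oc(CCc3ccccc3)cc(=O)c12 | intermediate
11 | 4-[8-methoxy-4-oxo-2-(2-phenylethyl)chromen-5-yl]but-3-yn-2-one | CC(=O)C#Cc1ccc(OC)c2oc(CCc3ccccc3)cc(=O)c12 | intermediate
12 | succinic anhydride | O=C1CCC(=O)O1 | starting material
13 | 2,5-bis(trimethylsilyloxy)furan | C[Si](C)(C)Oc1ccc(O[Si](C)(C)C)o1 | intermediate
14 | 2-acetyl-3-[8-methoxy-4-oxo-2-(2-phenylethyl)chromen-5-yl]-1,4-bis(trimethylsilyloxy)-7-oxabicyclo[2.2.1]hepta-2,5-diene (racemic, one enantiomer drawn; not isolated) | CC(=O)C1=C(c3ccc(OC)c4oc(CCc5ccccc5)cc(=O)c34)[C@@]2(O[Si](C)(C)C)C=C[C@]1(O[Si](C)(C)C)O2 | intermediate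
15 | 2-acetyl-3-[8-methoxy-4-oxo-2-(2-phenylethyl)chromen-5-yl]-1,4-benzoquinone | CC(=O)C1=C(c2ccc(OC)c3oc(CCc4ccccc4)cc(=O)c23)C(=O)C=CC1=O | intermediate
16 | 5-(2-acetyl-3,6-dihydroxyphenyl)-8-methoxy-2-(2-phenylethyl)chromen-4-one | CC(=O)c1c(O)ccc(O)c1-c1ccc(OC)c2oc(CCc3ccccc3)cc(=O)c12 | intermediate
17 | 3-phenylpropanoyl chloride | O=C(Cl)CCc1ccccc1 | starting material
18 | 2-acetyl-3-[8-methoxy-4-oxo-2-(2-phenylethyl)chromen-5-yl]-1,4-phenylene bis(3-phenylpropanoate) | CC(=O)c1c(OC(=O)CCc2ccccc2)ccc(OC(=O)CCc2ccccc2)c1-c1ccc(OC)c2oc(CCc3ccccc3)cc(=O)c12 | intermediate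
19 | 4-hydroxy-2-[8-methoxy-4-oxo-2-(2-phenylethyl)chromen-5-yl]-3-(3-oxo-5-phenylpentanoyl)phenyl 3-phenylpropanoate (not isolated) | O=C(CC(=O)CCc1ccccc1)c1c(O)ccc(OC(=O)CCc2ccccc2)c1-c1ccc(OC)c2oc(CCc3ccccc3)cc(=O)c12 | intermediate
20 | 8'-methoxy-4,4'-dioxo-2,2'-bis(2-phenylethyl)-4H,4'H-[5,5'-bichromen]-6-yl 3-phenylpropanoate (not isolated) | O=C(CCc1ccccc1)Oc1ccc2oc(CCc3ccccc3)cc(=O)c2c1-c1ccc(OC)c2oc(CCc3ccccc3)cc(=O)c12 | intermediate
21 | 6-hydroxy-8'-methoxy-2,2'-bis(2-phenylethyl)-4H,4'H-[5,5'-bichromene]-4,4'-dione | Oc1ccc2oc(CCc3ccccc3)cc(=O)c2c1-c1ccc(OC)c2oc(CCc3ccccc3)cc(=O)c12 | intermediate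
22 | 6,8'-dihydroxy-2,2'-bis(2-phenylethyl)-4H,4'H-[5,5'-bichromene]-4,4'-dione | O=c1cc(CCc2ccccc2)oc2ccc(O)c(-c3ccc(O)c4oc(CCc5ccccc5)cc(=O)c34)c12 | target

**Step count**
Total: 13 steps. Longest linear sequence: 12 steps (steps 1–7 and 9–13, from 2,3-dimethoxybenzaldehyde); step 8 is a one-step branch.

**Steps most likely to fail**

Step 9. The adduct may collapse to the quinone while diene is still present, so that a second cycloaddition at the unsubstituted quinone double bond consumes the product. Alternatively, hydrolytic loss of the furan, or an open-chain Michael addition without ring closure, may outrun a slow cycloaddition to the twisted, hindered ynone. The fallback sets out from 11 and keeps the [4+2] construction of ring A, but uses commercial 2-methoxyfuran (toluene, rt to 60 °C), which is more robust and delivers ring A at the hydroquinone level, so no quinone is ever exposed to diene. The nucleophilic C5 terminus of the furan should bond to the aryl-bearing alkyne carbon and give the bridged adduct 2-acetyl-1-methoxy-3-[8-methoxy-4-oxo-2-(2-phenylethyl)chromen-5-yl]-7-oxabicyclo[2.2.1]hepta-2,5-diene F1. This opens at its ketal bridgehead and aromatises by proton loss to 5-(2-acetyl-6-hydroxy-3-methoxyphenyl)-8-methoxy-2-(2-phenylethyl)chromen-4-one F2. Chelation-controlled cleavage of the methoxy group next to the acetyl group (BCl3, CH2Cl2, −78 → 0 °C, as in step 4) then gives 16, where the route is rejoined; compound 15 and step 10 are bypassed.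

Step 12. Lateral deprotonation of the C2' side chain of unit B and loss of ketene from the aryl esters by elimination may consume the amide base, so that the hindered acetyl enolate does not transfer the acyl group cleanly. The fallback sets out from 16 and avoids strong base and ester intermediates altogether. A Kabbe condensation with 3-phenylpropanal (pyrrolidine, MeOH, 60 °C, under argon; enamine aldol condensation followed by oxa-Michael closure of the C8a phenol) should give 6-hydroxy-5-[8-methoxy-4-oxo-2-(2-phenylethyl)chromen-5-yl]-2-(2-phenylethyl)chroman-4-one F3 as a mixture of stereoisomers. Dehydrogenation with I2 (cat.) in DMSO at 120 °C removes the new centre and gives 21, where the route is rejoined; compounds 17–20 are not needed.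

Step 6. Oxidative addition at the peri-hindered, methoxy-substituted C5'–Br bond may be slow, leaving the copper acetylide to dimerise oxidatively and the amine to isomerise the propargylic alcohol. The fallback sets out from 9 and 8 and replaces the copper/amine system by a Stille coupling. C-stannylation of 9 (n-BuLi, 2 equiv, THF, −78 °C; then Bu3SnCl) gives 4-(tributylstannyl)but-3-yn-2-ol F4. Coupling of F4 with 8 (Pd(PPh3)4, toluene, 100 °C) transfers the alkynyl group under neutral conditions and gives 10, where the route is rejoined.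

**Further compounds**
F1 | step 9 | 2-acetyl-1-methoxy-3-[8-methoxy-4-oxo-2-(2-phenylethyl)chromen-5-yl]-7-oxabicyclo[2.2.1]hepta-2,5-diene (racemic, one enantiomer drawn) | CC(=O)C1=C(c3ccc(OC)c4oc(CCc5ccccc5)cc(=O)c34)[C@H]2C=C[C@]1(OC)O2
F2 | step 9 | 5-(2-acetyl-6-hydroxy-3-methoxyphenyl)-8-methoxy-2-(2-phenylethyl)chromen-4-one | CC(=O)c1c(OC)ccc(O)c1-c1ccc(OC)c2oc(CCc3ccccc3)cc(=O)c12
F3 | step 12 | 6-hydroxy-5-[8-methoxy-4-oxo-2-(2-phenylethyl)chromen-5-yl]-2-(2-phenylethyl)chroman-4-one (mixture of stereoisomers) | Oc1ccc2OC(CCc3ccccc3)CC(=O)c2c1-c1ccc(OC)c2oc(CCc3ccccc3)cc(=O)c12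
F4 | step 6 | 4-(tributylstannyl)but-3-yn-2-ol (racemic) | CCCC[Sn](CCCC)(CCCC)C#CC(C)O
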